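The cyclohexenone is read as a masked cyclohexane-1,3-dione: ring carbons C1 (C=O) and C3 (C–OMe) are both at carbonyl level with C2 between them, and the ketal carbon C4 is α to C3. This 1,3-dioxygenated ring pattern lets one operation, an enantioselective Michael–Claisen [3+3] annulation, join a methylglyoxal-derived mixed acetal ketone (C2–C3–C4, already carrying methoxy and aryloxy) to methyl 2-allylacrylate (C5–C6–C1): conjugate addition forms C4–C5 and the quaternary ketal stereocenter, Claisen acylation forms C1–C2. Both precursors are acyclic. O-Methylation of the dione and a kinetic protonation that sets C6 finish the synthesis.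

Key step: step 5

Remark: ring atoms are numbered C1 (C=O), C2 (=CH), C3 (C–OMe), C4 (ketal), C5 (CH2), C6 (CH–allyl), the target is (4R,6S) with aryloxy and allyl cis, and whichever of the two pseudoenantiomeric cinchona-ammonium salts gives the R sense of induction is used in step 5.

Step 1
Reactants: 1 3,4-dimethoxyphenol
Product: 2 4-(allyloxy)-1,2-dimethoxybenzene
Conditions: allyl bromide, K2CO3, acetone, reflux
Reagents that add atoms: allyl bromide, C=CCBr
Why: Williamson O-allylation of the phenoxide by SN2 displacement on allyl bromide should be clean, and no stereocenter is formed.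

Step 2
Reactants: 2 4-(allyloxy)-1,2-dimethoxybenzene
Product: 3 2-allyl-4,5-dimethoxyphenol
Conditions: N,N-diethylaniline, 200 °C
Reagents that add atoms: none
Why: The aromatic Claisen rearrangement ([3,3] shift, then tautomerisation) should deliver the allyl group to the free ortho position para to a methoxy group rather than to the ortho position flanked by methoxy, and no stereocenter is formed.

Step 3
Reactants: 3 2-allyl-4,5-dimethoxyphenol; 4 1,1-dimethoxypropan-2-one
Product: 6 1-(2-allyl-4,5-dimethoxyphenoxy)-1-methoxypropan-2-one (racemic), via bromo ether 5 (not isolated)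
Conditions: 4, Me3SiBr (1.0 equiv), CH2Cl2, 0 °C; then 3, iPr2NEt, 0 °C to rt
Reagents that add atoms: none
Why: Acetal-to-α-bromo-ether exchange with Me3SiBr followed by O-alkylation of the phenol at the doubly activated (α-alkoxy, α-keto) C–Br bond should give the mixed aryl methyl acetal, whose racemic acetal center is erased by enolisation in step 5.

Step 4
Reactants: 7 methyl 2-(bromomethyl)acrylate
Product: 8 methyl 2-methylidenepent-4-enoate (methyl 2-allylacrylate)
Conditions: CH2=CHMgBr, CuI (10 mol %), THF, −78 °C
Reagents that add atoms: vinylmagnesium bromide, C=C[Mg]Br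
Why: Copper-catalysed allylic substitution of the bromide by the vinyl Grignard reagent (SN2 and SN2′ paths give the same product) should outrun 1,2-addition to the ester at low temperature, and no stereocenter is formed.

Step 5
Reactants: 6 1-(2-allyl-4,5-dimethoxyphenoxy)-1-methoxypropan-2-one; 8 methyl 2-methylidenepent-4-enoate
Product: 10 (4R)-6-allyl-4-(2-allyl-4,5-dimethoxyphenoxy)-4-methoxycyclohexane-1,3-dione (mixture of C6 epimers), via keto ester 9 (not isolated)
Conditions: O-allyl-N-(9-anthracenylmethyl)cinchonidinium or -cinchoninium bromide (10 mol %, whichever delivers the 4R configuration), CsOH·H2O (20 mol %), toluene/CH2Cl2, −40 °C; then KOtBu (2.5 equiv), THF, −40 to 0 °C; AcOH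
Reagents that add atoms: none
Why: Proposed new method: under solid–liquid phase transfer the acetal C–H of 6 (flanked by C=O, OMe and OAr, estimated to be several pKa units more acidic than the methyl group) is deprotonated and the tetrasubstituted enolate, ion-paired with the cinchona-ammonium cation, adds to the CH2 terminus of 8 to form C4–C5 and, after proton transfer, keto ester 9; KOtBu then enolises the methyl ketone (its only enolisable position), which attacks the ester in a 6-(enolendo)-exo-trig Claisen (Dieckmann-type) closure to form C1–C2, expels methoxide and ends as the diketonate, which makes the closure irreversible. The closest known reaction types are the consecutive Michael–Claisen synthesis of cyclohexane-1,3-diones from methyl ketones and acrylates and the cinchona-ammonium phase-transfer Michael addition of glycine-imine enolates of similar acidity to acrylates; new is the acyclic α-aryloxy-α-methoxy ketone enolate as the prochiral nucleophile that creates a quaternary mixed-ketal stereocenter. C4 is set by the catalyst, whose anthracenylmethyl and quinoline walls should leave one face of the bound enolate open, whereas C6 is formed without control and is set in step 7. The step needs site-selective enolisation (secured by the two α-oxygen substituents), one dominant enolate geometry (expected with the less basic aryloxy oxygen syn to the oxido group) and closure faster than retro-Michael racemisation (secured by low temperature and the six-membered transition state).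

Step 6
Reactants: 10 (4R)-6-allyl-4-(2-allyl-4,5-dimethoxyphenoxy)-4-methoxycyclohexane-1,3-dione
Product: 11 (4R)-6-allyl-4-(2-allyl-4,5-dimethoxyphenoxy)-3,4-dimethoxycyclohex-2-en-1-one (mixture of C6 epimers)
Conditions: Me3SiCHN2 (1.5 equiv), toluene/MeOH 4:1, 0 °C
Reagents that add atoms: (trimethylsilyl)diazomethane, C[Si](C)(C)C=[N+]=[N-]
Why: Diazomethane-type O-methylation of the vinylogous acid should trap the enol tautomer expected to dominate, with the carbonyl at the alkyl-flanked C1 and the hydroxyl at C3 next to the electron-poor ketal carbon, under neutral conditions that spare the mixed ketal, and no new stereocenter is formed.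

Step 7
Reactants: 11 (4R)-6-allyl-4-(2-allyl-4,5-dimethoxyphenoxy)-3,4-dimethoxycyclohex-2-en-1-one
Product: 13 (4R,6S)-6-allyl-4-(2-allyl-4,5-dimethoxyphenoxy)-3,4-dimethoxycyclohex-2-en-1-one (target), via lithium dienolate 12 (not isolated)
Conditions: LiN(iPr)2 (1.2 equiv), THF, −78 °C; then 2,6-di-tert-butyl-4-methylphenol (2 equiv), −78 °C; aq. NH4Cl
Reagents that add atoms: none
Why: Deprotonation at C6 followed by kinetic protonation of the cross-conjugated dienolate by the bulky phenol should occur on the face opposite the pseudoaxial aryloxy group at C4 (the larger C4 substituent sits axial to avoid A(1,2) strain with the C3 methoxy group), placing H trans and allyl cis to aryloxy and so setting C6 as S under substrate control.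

Compound list
1 | 3,4-dimethoxyphenol | COc1ccc(O)cc1OC | starting material
2 | 4-(allyloxy)-1,2-dimethoxybenzene | C=CCOc1ccc(OC)c(OC)c1 | intermediate
3 | 2-allyl-4,5-dimethoxyphenol | C=CCc1cc(OC)c(OC)cc1O | intermediate
4 | 1,1-dimethoxypropan-2-one | CC(=O)C(OC)OC | starting material
5 | 1-bromo-1-methoxypropan-2-one (racemic, not isolated) | CC(=O)C(Br)OC | intermediate
6 | 1-(2-allyl-4,5-dimethoxyphenoxy)-1-methoxypropan-2-one (racemic) | CC(=O)C(OC)Oc1cc(OC)c(OC)cc1CC=C | intermediate
7 | methyl 2-(bromomethyl)acrylate | C=C(CBr)C(=O)OC | starting material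
8 | methyl 2-methylidenepent-4-enoate | C=CCC(=C)C(=O)OC | intermediate
9 | methyl (4R)-2-allyl-4-(2-allyl-4,5-dimethoxyphenoxy)-4-methoxy-5-oxohexanoate (C2 epimers, not isolated) | C=CCc1cc(OC)c(OC)cc1O[C@](OC)(CC(CC=C)C(=O)OC)C(C)=O | intermediate
10 | (4R)-6-allyl-4-(2-allyl-4,5-dimethoxyphenoxy)-4-methoxycyclohexane-1,3-dione (C6 epimers) | C=CCc1cc(OC)c(OC)cc1O[C@]1(OC)CC(CC=C)C(=O)CC1=O | intermediate
11 | (4R)-6-allyl-4-(2-allyl-4,5-dimethoxyphenoxy)-3,4-dimethoxycyclohex-2-en-1-one (C6 epimers) | C=CCc1cc(OC)c(OC)cc1O[C@]1(OC)CC(CC=C)C(=O)C=C1OC | intermediate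
12 | lithium dienolate of 11 (oxido at C1, double bonds C1=C6 and C2=C3, 4R retained, not isolated) | C=CCc1cc(OC)c(OC)cc1O[C@]1(OC)CC(CC=C)=C([O-])C=C1OC.[Li+] | intermediate
13 | (4R,6S)-6-allyl-4-(2-allyl-4,5-dimethoxyphenoxy)-3,4-dimethoxycyclohex-2-en-1-one | C=CCc1cc(OC)c(OC)cc1O[C@]1(OC)C[C@H](CC=C)C(=O)C=C1OC | target

Total step count: 7. Longest linear sequence: 6 steps (steps 1, 2, 3, 5, 6, 7).

Steps most likely to fail

Step 5 (proposed new method). The ion-paired enolate may react through both double-bond geometries, or too slowly with the α-substituted acrylate at low temperature, so that facial discrimination at C4 is poor. Retro-Michael equilibration in the second stage would erode it further. The fallback uses known chemistry and sets out from ketone 6 and acrylate 8. The annulation is run without chiral catalyst as the classical consecutive Michael–Claisen process (KOtBu, THF/tBuOH, −20 to 0 °C). It gives, through the racemic keto ester F1, the racemic dione F2. The conditions of steps 6 and 7 then give the racemic enol ether F3, the racemic lithium dienolate F4 and the racemic cis product F5. F5 is resolved by preparative chromatography on a chiral stationary phase (amylose tris(3,5-dimethylphenylcarbamate), supercritical CO2/MeOH). The route is rejoined at target 13.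

Step 6. Methylation may take place at the sterically more accessible C1 oxygen, giving the transposed enol ether, or at carbon. The fallback builds the enol ether regiospecifically through the alcohol oxidation level and sets out from ketone 6. The annulation partner is 2-methylidenepent-4-enal F6, made from pent-4-enal, aqueous formaldehyde and a pyrrolidine/propionic acid catalyst. Phase-transfer Michael addition as in step 5 gives the keto aldehyde F7, which is not isolated. Intramolecular aldol addition (K2CO3, MeOH, 0 °C) gives the β-hydroxy ketone F8, whose ketone can enolise only toward the future C2. Silylation (Et3SiCl, imidazole) gives the silyl ether F9. O-Methylation of its potassium enolate (KN(SiMe3)2, then Me2SO4, THF/DMPU, −78 °C) gives the methyl enol ether F10. Desilylation (Bu4NF) gives the allylic alcohol F11. Oxidation with MnO2 rejoins the route at compound 11.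

Step 7. Facial selectivity in the protonation of dienolate 12 may be reversed (proton delivered syn to the aryloxy group), leading mainly to the C6 epimer. A carbon electrophile and a proton should choose the same face of such a dienolate, so the fallback introduces the allyl group as the electrophile. It sets out from ketone 6. The annulation of step 5 is run with methyl acrylate and gives, through the keto ester F12, the des-allyl dione F13. O-Methylation as in step 6 gives the enone F14. Its lithium dienolate F15 (LiN(iPr)2, THF, −78 °C) is alkylated at C6 with allyl bromide, the known α′-alkylation of a vinylogous ester enolate. The route is rejoined at target 13.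

Further compounds
F1 | step 5 | racemic methyl 2-allyl-4-(2-allyl-4,5-dimethoxyphenoxy)-4-methoxy-5-oxohexanoate | C=CCc1cc(OC)c(OC)cc1OC(OC)(CC(CC=C)C(=O)OC)C(C)=O
F2 | step 5 | racemic 6-allyl-4-(2-allyl-4,5-dimethoxyphenoxy)-4-methoxycyclohexane-1,3-dione | C=CCc1cc(OC)c(OC)cc1OC1(OC)CC(CC=C)C(=O)CC1=O
F3 | step 5 | racemic 6-allyl-4-(2-allyl-4,5-dimethoxyphenoxy)-3,4-dimethoxycyclohex-2-en-1-one | C=CCc1cc(OC)c(OC)cc1OC1(OC)CC(CC=C)C(=O)C=C1OC
F4 | step 5 | racemic lithium dienolate of F3 | C=CCc1cc(OC)c(OC)cc1OC1(OC)CC(CC=C)=C([O-])C=C1OC.[Li+]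
F5 | step 5 | racemic cis product, 1:1 pair of 13 and its (4S,6R)-enantiomer | C=CCc1cc(OC)c(OC)cc1O[C@]1(OC)C[C@H](CC=C)C(=O)C=C1OC.C=CCc1cc(OC)c(OC)cc1O[C@@]1(OC)C[C@@H](CC=C)C(=O)C=C1OC
F6 | step 6 | 2-methylidenepent-4-enal | C=CCC(=C)C=O
F7 | step 6 | (4R)-2-allyl-4-(2-allyl-4,5-dimethoxyphenoxy)-4-methoxy-5-oxohexanal (C2 epimers) | C=CCc1cc(OC)c(OC)cc1O[C@](OC)(CC(CC=C)C=O)C(C)=O
F8 | step 6 | (2R)-4-allyl-2-(2-allyl-4,5-dimethoxyphenoxy)-5-hydroxy-2-methoxycyclohexan-1-one (mixture at C4 and C5) | C=CCc1cc(OC)c(OC)cc1O[C@]1(OC)CC(CC=C)C(O)CC1=O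
F9 | step 6 | (2R)-4-allyl-2-(2-allyl-4,5-dimethoxyphenoxy)-2-methoxy-5-(triethylsilyloxy)cyclohexan-1-one | C=CCc1cc(OC)c(OC)cc1O[C@]1(OC)CC(CC=C)C(O[Si](CC)(CC)CC)CC1=O
F10 | step 6 | {[(4R)-6-allyl-4-(2-allyl-4,5-dimethoxyphenoxy)-3,4-dimethoxycyclohex-2-en-1-yl]oxy}triethylsilane | C=CCc1cc(OC)c(OC)cc1O[C@]1(OC)CC(CC=C)C(O[Si](CC)(CC)CC)C=C1OC
F11 | step 6 | (4R)-6-allyl-4-(2-allyl-4,5-dimethoxyphenoxy)-3,4-dimethoxycyclohex-2-en-1-ol | C=CCc1cc(OC)c(OC)cc1O[C@]1(OC)CC(CC=C)C(O)C=C1OC
F12 | step 7 | methyl (4R)-4-(2-allyl-4,5-dimethoxyphenoxy)-4-methoxy-5-oxohexanoate | C=CCc1cc(OC)c(OC)cc1O[C@](OC)(CCC(=O)OC)C(C)=O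
F13 | step 7 | (4R)-4-(2-allyl-4,5-dimethoxyphenoxy)-4-methoxycyclohexane-1,3-dione | C=CCc1cc(OC)c(OC)cc1O[C@]1(OC)CCC(=O)CC1=O
F14 | step 7 | (4R)-4-(2-allyl-4,5-dimethoxyphenoxy)-3,4-dimethoxycyclohex-2-en-1-one | C=CCc1cc(OC)c(OC)cc1O[C@]1(OC)CCC(=O)C=C1OC
F15 | step 7 | lithium dienolate of F14 (ketal configuration unchanged) | C=CCc1cc(OC)c(OC)cc1O[C@]1(OC)CC=C([O-])C=C1OC.[Li+]
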